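**Plan**
- Retrosynthetic cuts, in order: (a) the S–C bond of the allyl sulfone (allyl bromide + 2-guanidinoethanesulfinate); (b) the two E-trisubstituted chain alkenes at their vinylic C–C bonds (alkyne methylalumination, alkenyl–alkyl Negishi coupling, acetylide alkylation); (c) the bond from the quaternary ring carbon to the first chain CH2.
- Enabling feature: the quaternary carbon C1 of the cyclohexene ring is allylic to the ring C2=C3 alkene, so C3=C2–C1–CH2–C(=O) is a Claisen retron. An Eschenmoser–Claisen rearrangement of (1R,4R)-2,3,4-trimethylcyclohex-2-en-1-ol makes that bond, the quaternary centre and the 2-methylcyclohex-2-ene in one event.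
- Forward order: the six-membered ring is built first (Michael addition, aldol condensation, β-methylation), the rearrangement then joins ring and a two-carbon amide arm, and the chain is grown outward (C2, then C4, then C1) and capped with the sulfone–guanidine.
- Stereochemistry: the secondary methyl comes from the enamine-catalysed Michael step, the carbinol from CBS reduction, the quaternary carbon from 1,3-chirality transfer out of the carbinol, and both E-alkenes from syn-carboalumination.

Key step: step 6

Remark: the guanidine is formed as its hydrobromide and set free as the neutral base drawn for the target by a cold basic work-up; hypotaurine and (4-bromobut-1-yn-1-yl)trimethylsilane are taken as purchasable.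

**Route**

Step 1
Reactants: 1 propanal; 2 pent-1-en-3-one
Product: 3 (2R)-2-methyl-5-oxoheptanal
Conditions: (S)-2-[methoxy(diphenyl)methyl]pyrrolidine (5 mol %), ethyl 3,4-dihydroxybenzoate (20 mol %), neat, 4 °C
Reagents that add atoms: none
Why: Enamine-catalysed asymmetric Michael addition of an aldehyde to a vinyl ketone, in which the E-enamine of propanal is attacked on the face away from the methoxydiphenylmethyl group, which should set the (R)-methyl centre.

Step 2
Reactants: 3 (2R)-2-methyl-5-oxoheptanal
Product: 4 (4R)-2,4-dimethylcyclohex-2-en-1-one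
Conditions: LiOH (cat.), i-PrOH, rt
Reagents that add atoms: none
Why: Intramolecular aldol condensation in which the ethyl ketone α-CH2 adds to the aldehyde (the only six-membered closure) and dehydrates, so the aldehyde α-centre becomes the γ-carbon C4 and should survive the mild base with little epimerisation.

Step 3
Reactants: 4 (4R)-2,4-dimethylcyclohex-2-en-1-one
Product: 5 trimethyl{[(3S,4R)-2,3,4-trimethylcyclohex-1-en-1-yl]oxy}silane
Conditions: MeMgBr, CuBr·SMe2 (5 mol %), TMSCl, HMPA, THF, −78 °C; Et3N quench
Reagents that add atoms: methylmagnesium bromide, C[Mg]Br; chlorotrimethylsilane, C[Si](C)(C)Cl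
Why: Copper-catalysed, TMSCl-accelerated conjugate addition with in situ O-silylation gives the regiodefined tetrasubstituted enol ether; methyl should add anti to the C4 methyl, and the C3 centre is erased in step 4 in any case.

Step 4
Reactants: 5 trimethyl{[(3S,4R)-2,3,4-trimethylcyclohex-1-en-1-yl]oxy}silane
Product: 6 (4R)-2,3,4-trimethylcyclohex-2-en-1-one
Conditions: Pd(OAc)2 (10 mol %), O2 (1 atm), DMSO, rt
Reagents that add atoms: none
Why: Saegusa–Ito oxidation, in which the enolate of divalent palladium loses the ring C3 hydride to give the conjugated tetrasubstituted enone while oxygen reoxidises zerovalent palladium; the neutral conditions should leave C4 untouched.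

Step 5
Reactants: 6 (4R)-2,3,4-trimethylcyclohex-2-en-1-one
Product: 7 (1R,4R)-2,3,4-trimethylcyclohex-2-en-1-ol
Conditions: (S)-2-methyl-CBS-oxazaborolidine (20 mol %), BH3·SMe2, THF, −20 °C; MeOH quench
Reagents that add atoms: none
Why: Corey–Bakshi–Shibata reduction, in which the catalyst treats the fully substituted alkenyl arm as the large group and should deliver hydride to give the (1R)-carbinol, trans to the C4 methyl, under reagent control over the remote ring methyl.

Step 6
Reactants: 7 (1R,4R)-2,3,4-trimethylcyclohex-2-en-1-ol; 8 N,N-dimethylacetamide dimethyl acetal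
Product: 10 2-[(1S,6R)-1,2,6-trimethylcyclohex-2-en-1-yl]-N,N-dimethylacetamide, via ketene N,O-acetal 9 (not isolated)
Conditions: xylenes, 140 °C, MeOH distilled off
Reagents that add atoms: none
Why: Exchange of the C1 hydroxyl of 7 into the amide acetal and loss of a second methanol give ketene N,O-acetal 9, which undergoes a concerted suprafacial [3,3]-sigmatropic shift across the ring allyl unit C1(O)–C2=C3: the C1–O bond breaks, the alkene moves to C1=C2 and the ketene-acetal CH2 bonds to C3, driven by formation of the amide carbonyl. The closest known reaction type is the Eschenmoser–Claisen rearrangement of 3-substituted cyclohex-2-en-1-ols, a standard route to quaternary ring carbons. No ring is closed; only a transient six-membered transition state is traversed. The one new stereocentre, the quaternary carbon, is controlled by the C1 carbinol through 1,3-chirality transfer, the carbon arriving on the ring face from which oxygen departs; because that oxygen is trans to the C4 methyl, the acetamide arm ends trans to the secondary methyl and the two ring methyls end cis, as in the target. The step needs the [3,3] shift to win over ionisation or 1,4-elimination to a diene and needs full facial fidelity: the acid-free thermal conditions exclude allyl cation pathways, and the new bond forms on the face anti to the C4 methyl, so the existing centre reinforces the transfer. The same event places the trisubstituted double bond exactly where the 2-methylcyclohex-2-ene of the target needs it.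

Step 7
Reactants: 10 2-[(1S,6R)-1,2,6-trimethylcyclohex-2-en-1-yl]-N,N-dimethylacetamide
Product: 11 2-[(1S,6R)-1,2,6-trimethylcyclohex-2-en-1-yl]ethan-1-ol
Conditions: LiEt3BH, THF, 0 °C to rt; H2O
Reagents that add atoms: none
Why: Lithium triethylborohydride reduces tertiary N,N-dimethylamides to primary alcohols with C–N cleavage, and the ring alkene and both stereocentres are inert to it.

Step 8
Reactants: 11 2-[(1S,6R)-1,2,6-trimethylcyclohex-2-en-1-yl]ethan-1-ol
Product: 12 (5R,6S)-6-(2-iodoethyl)-1,5,6-trimethylcyclohex-1-ene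
Conditions: I2, PPh3, imidazole, CH2Cl2, 0 °C to rt
Reagents that add atoms: iodine, [I][I]
Why: Appel-type iodination, an SN2 displacement of the alkoxyphosphonium by iodide at an unhindered primary carbon.

Step 9
Reactants: 12 (5R,6S)-6-(2-iodoethyl)-1,5,6-trimethylcyclohex-1-ene
Product: 13 (5R,6S)-6-(but-3-yn-1-yl)-1,5,6-trimethylcyclohex-1-ene
Conditions: lithium acetylide–ethylenediamine complex, DMSO, rt
Reagents that add atoms: lithium acetylide–ethylenediamine complex, [Li]C#C.NCCN
Why: SN2 alkylation of an acetylide by a primary iodide in a dipolar solvent, which should outpace E2 elimination.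

Step 10
Reactants: 13 (5R,6S)-6-(but-3-yn-1-yl)-1,5,6-trimethylcyclohex-1-ene
Product: 15 (5R,6S)-6-[(3E)-4-iodo-3-methylbut-3-en-1-yl]-1,5,6-trimethylcyclohex-1-ene, via alkenylalane 14 (not isolated)
Conditions: AlMe3, Cp2ZrCl2 (20 mol %), CH2Cl2, 0 °C to rt; then I2, THF, −30 °C
Reagents that add atoms: trimethylaluminium, C[Al](C)C; iodine, [I][I]
Why: Zirconium-catalysed methylalumination (Negishi carboalumination) adds methyl and aluminium syn across the terminal alkyne with aluminium on the terminal carbon, and iodinolysis with retention should give the (E)-iodoalkene; the trisubstituted ring alkene is inert.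

Step 11
Reactants: 15 (5R,6S)-6-[(3E)-4-iodo-3-methylbut-3-en-1-yl]-1,5,6-trimethylcyclohex-1-ene; 16 (4-bromobut-1-yn-1-yl)trimethylsilane
Product: 18 trimethyl{(5E)-6-methyl-8-[(1S,6R)-1,2,6-trimethylcyclohex-2-en-1-yl]oct-5-en-1-yn-1-yl}silane, via alkylzinc bromide 17 (not isolated)
Conditions: 16, Zn dust, LiCl, THF, 50 °C; then 15, Pd(PPh3)4 (5 mol %), THF, rt
Reagents that add atoms: none
Why: Negishi alkenyl–alkyl cross-coupling (oxidative addition of the alkenyl iodide to zerovalent palladium, transmetalation from the homopropargylzinc, reductive elimination) proceeds with retention of the E geometry and builds the 1,5-enyne.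

Step 12
Reactants: 18 trimethyl{(5E)-6-methyl-8-[(1S,6R)-1,2,6-trimethylcyclohex-2-en-1-yl]oct-5-en-1-yn-1-yl}silane
Product: 19 (5R,6S)-1,5,6-trimethyl-6-[(3E)-3-methyloct-3-en-7-yn-1-yl]cyclohex-1-ene
Conditions: K2CO3 (cat.), MeOH, rt
Reagents that add atoms: none
Why: Base-catalysed methanolysis of the alkynyl C–Si bond frees the terminal alkyne without touching the alkenes.

Step 13
Reactants: 19 (5R,6S)-1,5,6-trimethyl-6-[(3E)-3-methyloct-3-en-7-yn-1-yl]cyclohex-1-ene
Product: 22 (2E,6E)-3,7-dimethyl-9-[(1S,6R)-1,2,6-trimethylcyclohex-2-en-1-yl]nona-2,6-dien-1-ol, via alkenylalane 20 (not isolated), via lithium alanate 21 (not isolated)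
Conditions: AlMe3, Cp2ZrCl2 (20 mol %), CH2Cl2, rt; then n-BuLi, THF, −78 °C; then (CH2O)n, rt
Reagents that add atoms: trimethylaluminium, C[Al](C)C; paraformaldehyde (as formaldehyde), C=O
Why: A second syn-methylalumination sets the second E-trisubstituted alkene, and the alanate made with n-BuLi is nucleophilic enough to add to formaldehyde with retention, giving the (E)-allylic alcohol.

Step 14
Reactants: 22 (2E,6E)-3,7-dimethyl-9-[(1S,6R)-1,2,6-trimethylcyclohex-2-en-1-yl]nona-2,6-dien-1-ol
Product: 23 (5R,6S)-6-[(3E,7E)-9-bromo-3,7-dimethylnona-3,7-dien-1-yl]-1,5,6-trimethylcyclohex-1-ene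
Conditions: PBr3, Et2O, 0 °C
Reagents that add atoms: phosphorus tribromide, BrP(Br)Br
Why: Standard conversion of a primary allylic (farnesol-type) alcohol to the bromide by SN2 displacement of the phosphite ester, which should keep the alkene geometry at low temperature.

Step 15
Reactants: 24 hypotaurine (2-aminoethanesulfinic acid)
Product: 25 2-guanidinoethanesulfinic acid (hypotaurocyamine, zwitterion)
Conditions: 1H-pyrazole-1-carboxamidine hydrochloride, NaOH (1 equiv), H2O, rt, argon
Reagents that add atoms: 1H-pyrazole-1-carboxamidine hydrochloride, Cl.NC(=N)n1cccn1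
Why: Amine guanylation by amidine transfer from the pyrazole reagent, with the sulfinate as a spectator and oxygen excluded to avoid oxidation to the sulfonate.

Step 16
Reactants: 23 (5R,6S)-6-[(3E,7E)-9-bromo-3,7-dimethylnona-3,7-dien-1-yl]-1,5,6-trimethylcyclohex-1-ene; 25 2-guanidinoethanesulfinic acid
Product: 27 agelasidine C, via guanidinium bromide 26 (not isolated)
Conditions: DMSO, rt, argon; then cold 1 M NaOH, extraction
Reagents that add atoms: none
Why: S-alkylation of a sulfinate by a primary allylic bromide (SN2 at the soft sulfur centre) should give the sulfone directly while the guanidine is masked as its own guanidinium, and the basic work-up frees the neutral guanidine.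

**Compound list**

1 | propanal | CCC=O | starting material
2 | pent-1-en-3-one (ethyl vinyl ketone) | CCC(=O)C=C | starting material
3 | (2R)-2-methyl-5-oxoheptanal | CCC(=O)CC[C@@H](C)C=O | intermediate
4 | (4R)-2,4-dimethylcyclohex-2-en-1-one | O=C1CC[C@@H](C)C=C1C | intermediate
5 | trimethyl{[(3S,4R)-2,3,4-trimethylcyclohex-1-en-1-yl]oxy}silane (3,4-trans) | C[Si](C)(C)OC1=C(C)[C@@H](C)[C@H](C)CC1 | intermediate
6 | (4R)-2,3,4-trimethylcyclohex-2-en-1-one | O=C1CC[C@@H](C)C(C)=C1C | intermediate
7 | (1R,4R)-2,3,4-trimethylcyclohex-2-en-1-ol (OH trans to the C4 methyl) | O[C@@H]1CC[C@@H](C)C(C)=C1C | intermediate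
8 | N,N-dimethylacetamide dimethyl acetal (1,1-dimethoxy-N,N-dimethylethan-1-amine) | CC(OC)(OC)N(C)C | starting material
9 | ketene N,O-acetal: N,N-dimethyl-1-{[(1R,4R)-2,3,4-trimethylcyclohex-2-en-1-yl]oxy}ethen-1-amine | C=C(N(C)C)O[C@@H]1CC[C@@H](C)C(C)=C1C | intermediate
10 | 2-[(1S,6R)-1,2,6-trimethylcyclohex-2-en-1-yl]-N,N-dimethylacetamide | CC1=CCC[C@@H](C)[C@]1(C)CC(=O)N(C)C | intermediate
11 | 2-[(1S,6R)-1,2,6-trimethylcyclohex-2-en-1-yl]ethan-1-ol | CC1=CCC[C@@H](C)[C@]1(C)CCO | intermediate
12 | (5R,6S)-6-(2-iodoethyl)-1,5,6-trimethylcyclohex-1-ene | CC1=CCC[C@@H](C)[C@]1(C)CCI | intermediate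
13 | (5R,6S)-6-(but-3-yn-1-yl)-1,5,6-trimethylcyclohex-1-ene | CC1=CCC[C@@H](C)[C@]1(C)CCC#C | intermediate
14 | alkenylalane: dimethyl{(1E)-2-methyl-4-[(1S,6R)-1,2,6-trimethylcyclohex-2-en-1-yl]but-1-en-1-yl}aluminium | CC1=CCC[C@@H](C)[C@]1(C)CC/C(C)=C/[Al](C)C | intermediate
15 | (5R,6S)-6-[(3E)-4-iodo-3-methylbut-3-en-1-yl]-1,5,6-trimethylcyclohex-1-ene | CC1=CCC[C@@H](C)[C@]1(C)CC/C(C)=C/I | intermediate
16 | (4-bromobut-1-yn-1-yl)trimethylsilane | C[Si](C)(C)C#CCCBr | starting material
17 | [4-(trimethylsilyl)but-3-yn-1-yl]zinc bromide | C[Si](C)(C)C#CCC[Zn]Br | intermediate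
18 | trimethyl{(5E)-6-methyl-8-[(1S,6R)-1,2,6-trimethylcyclohex-2-en-1-yl]oct-5-en-1-yn-1-yl}silane | CC1=CCC[C@@H](C)[C@]1(C)CC/C(C)=C/CCC#C[Si](C)(C)C | intermediate
19 | (5R,6S)-1,5,6-trimethyl-6-[(3E)-3-methyloct-3-en-7-yn-1-yl]cyclohex-1-ene | CC1=CCC[C@@H](C)[C@]1(C)CC/C(C)=C/CCC#C | intermediate
20 | alkenylalane: {(1E,5E)-2,6-dimethyl-8-[(1S,6R)-1,2,6-trimethylcyclohex-2-en-1-yl]octa-1,5-dien-1-yl}dimethylaluminium | CC1=CCC[C@@H](C)[C@]1(C)CC/C(C)=C/CC/C(C)=C/[Al](C)C | intermediate
21 | lithium butyl(dimethyl)alkenylalanate derived from 20 | CC1=CCC[C@@H](C)[C@]1(C)CC/C(C)=C/CC/C(C)=C/[Al-](C)(C)CCCC.[Li+] | intermediate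
22 | (2E,6E)-3,7-dimethyl-9-[(1S,6R)-1,2,6-trimethylcyclohex-2-en-1-yl]nona-2,6-dien-1-ol | CC1=CCC[C@@H](C)[C@]1(C)CC/C(C)=C/CC/C(C)=C/CO | intermediate
23 | (5R,6S)-6-[(3E,7E)-9-bromo-3,7-dimethylnona-3,7-dien-1-yl]-1,5,6-trimethylcyclohex-1-ene | CC1=CCC[C@@H](C)[C@]1(C)CC/C(C)=C/CC/C(C)=C/CBr | intermediate
24 | hypotaurine (2-aminoethanesulfinic acid) | NCCS(=O)O | starting material
25 | 2-guanidinoethanesulfinic acid (hypotaurocyamine) | NC(N)=NCCS(=O)O | intermediate
26 | agelasidine C hydrobromide (guanidinium bromide) | CC1=CCC[C@@H](C)[C@]1(C)CC/C(C)=C/CC/C(C)=C/CS(=O)(=O)CCN=C(N)N.Br | intermediate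
27 | agelasidine C: 2-{[(2E,6E)-3,7-dimethyl-9-[(1S,6R)-1,2,6-trimethylcyclohex-2-en-1-yl]nona-2,6-dien-1-yl]sulfonyl}ethylguanidine | CC1=CCC[C@@H](C)[C@]1(C)CC/C(C)=C/CC/C(C)=C/CS(=O)(=O)CCN=C(N)N | target

**Step count and risks**

Total steps: 16. Longest linear sequence: 15 (steps 1 to 14, then 16); step 15 is a one-step side branch.

Steps most likely to fail:

1. Step 4. Palladation of the fully substituted enol ether may be slow, β-hydride loss may occur from the C2 methyl group to give the exocyclic methylene ketone, and the C4 centre may epimerise through the dienol. The fallback sets out from 4 and returns at 6. Thiophenol with catalytic Et3N adds to 4 to give (4R)-2,4-dimethyl-3-(phenylsulfanyl)cyclohexan-1-one F1. N-Chlorosuccinimide followed by Et3N (chlorination next to sulfur, loss of HCl toward the ketone) gives (4R)-2,4-dimethyl-3-(phenylsulfanyl)cyclohex-2-en-1-one F2, in which the double bond is fixed at C2=C3. Me2CuLi then replaces the sulfanyl group by addition–elimination and gives 6.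

2. Step 6. The bond must form at a fully substituted alkene carbon flanked by two methyl-bearing carbons, so the sigmatropic shift may be outrun by thermal 1,4-elimination of the ketene acetal to a diene. The fallback sets out from 6 and returns at 11, replacing the rearrangement by a copper-mediated anti-SN2' substitution. Reduction of 6 with the enantiomeric (R)-oxazaborolidine and BH3·SMe2 gives the cis alcohol (1S,4R)-2,3,4-trimethylcyclohex-2-en-1-ol F3. Picolinic acid, DCC and DMAP give (1S,4R)-2,3,4-trimethylcyclohex-2-en-1-yl pyridine-2-carboxylate F4. VinylMgBr with CuBr·SMe2 (THF, −40 °C) delivers vinyl to the fully substituted alkene carbon anti to the chelating leaving group, hence trans to the secondary methyl, giving (5R,6S)-6-ethenyl-1,5,6-trimethylcyclohex-1-ene F5. 9-BBN, then NaOH/H2O2, hydroborates only the vinyl group and gives 11.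

3. Step 16. O-Alkylation to a sulfinate ester, SN2' attack leading to the tertiary sulfone, N-alkylation of the guanidine, or poor mutual solubility of the zwitterion and the lipophilic bromide may divert the coupling. The fallback sets out from 23 and returns at 27. 2-Aminoethanethiol hydrochloride with NaOMe in MeOH alkylates on sulfur to give 2-{[(2E,6E)-3,7-dimethyl-9-[(1S,6R)-1,2,6-trimethylcyclohex-2-en-1-yl]nona-2,6-dien-1-yl]sulfanyl}ethan-1-amine F6. 1H-Pyrazole-1-carboxamidine hydrochloride with i-Pr2NEt in DMF gives the guanidino sulfide hydrochloride F7. (NH4)6Mo7O24·4H2O (cat.) with H2O2 in EtOH at 0 °C oxidises sulfur only, giving agelasidine C hydrochloride F8, and cold NaOH frees 27.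

**Further compounds**

F1 | step 4 | (4R)-2,4-dimethyl-3-(phenylsulfanyl)cyclohexan-1-one (3,4-trans, C2 epimers) | O=C1CC[C@@H](C)[C@H](Sc2ccccc2)C1C
F2 | step 4 | (4R)-2,4-dimethyl-3-(phenylsulfanyl)cyclohex-2-en-1-one | O=C1CC[C@@H](C)C(Sc2ccccc2)=C1C
F3 | step 6 | (1S,4R)-2,3,4-trimethylcyclohex-2-en-1-ol | O[C@H]1CC[C@@H](C)C(C)=C1C
F4 | step 6 | (1S,4R)-2,3,4-trimethylcyclohex-2-en-1-yl pyridine-2-carboxylate | O=C(O[C@H]1CC[C@@H](C)C(C)=C1C)c1ccccn1
F5 | step 6 | (5R,6S)-6-ethenyl-1,5,6-trimethylcyclohex-1-ene | CC1=CCC[C@@H](C)[C@]1(C)C=C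
F6 | step 16 | 2-{[(2E,6E)-3,7-dimethyl-9-[(1S,6R)-1,2,6-trimethylcyclohex-2-en-1-yl]nona-2,6-dien-1-yl]sulfanyl}ethan-1-amine | CC1=CCC[C@@H](C)[C@]1(C)CC/C(C)=C/CC/C(C)=C/CSCCN
F7 | step 16 | 2-{[(2E,6E)-3,7-dimethyl-9-[(1S,6R)-1,2,6-trimethylcyclohex-2-en-1-yl]nona-2,6-dien-1-yl]sulfanyl}ethylguanidine hydrochloride | CC1=CCC[C@@H](C)[C@]1(C)CC/C(C)=C/CC/C(C)=C/CSCCN=C(N)N.Cl
F8 | step 16 | agelasidine C hydrochloride | CC1=CCC[C@@H](C)[C@]1(C)CC/C(C)=C/CC/C(C)=C/CS(=O)(=O)CCN=C(N)N.Cl
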